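Start from the leftover: of target made at one moment, the step target → over-reaction product leaves a half after each half-life it sits through, so count half-lives.

| flask | substrate | coupling partner | remark | time |
|---|---|---|---|---|
| noon | 0.034 M | 1.3 equiv | run made earlier |  |
| summer | 0.025 M | 1.3 equiv | run made earlier |  |
| south | 0.050 M | 5.20 equiv |  | 20 min |
| east | 0.050 M | 2.60 equiv |  | 20 min |
| south-west | 0.050 M | 1.30 equiv |  | 20 min |

| run | time / min | target / % | over-reaction product / % | substrate / % | side product B / % |
|---|---|---|---|---|---|
| noon | 0.500 | 10.7 | 1.7 | 90.2 | 1.4 |
| noon | 1.33 | 16.8 | 1.7 | 79.2 | 1.8 |
| noon | 3.00 | 33.0 | 3.7 | 61.2 | 4.2 |
| noon | 8.00 | 36.6 | 17.8 | 32.0 | 16.3 |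
| summer | 2.00 | 20.6 | 1.2 | 77.2 | 2.6 |
| summer | 4.00 | 29.7 | 5.2 | 60.3 | 3.7 |
| summer | 5.00 | 31.2 | 7.7 | 54.5 | 8.2 |
| summer | 8.00 | 33.4 | 10.8 | 40.7 | 13.0 |

(standard deviation of a reading: 1 percentage point)

- percent here means substrate units held: one side product B counts as two
- the analysis behind the earlier runs scatters by 1 percentage point, standard deviation
- reactions considered so far: substrate + coupling partner -> target; 2 coupling partner -> side product A; target -> over-reaction product; substrate + target -> side product B

* which of these there is most of at the end, counted by the substrate in it, south (target / over-reaction product / side product B / substrate)
* which of these there is most of at the end, counted by the substrate in it, east (target / over-reaction product / side product B / substrate)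
* which of these there is most of at the end, counted by the substrate in it, south-west (target / over-reaction product / side product B / substrate)
* amount of the one of these that there is most of at the end, in percent of the substrate charged, south
* amount of the one of these that there is most of at the end, in percent of the substrate charged, east
* amount of the one of these that there is most of at the end, in percent of the substrate charged, south-west

Read the constant as over-reaction product gained per minute over the mean target between two readings. The last two readings of the noon run give 0.0810 /min. The first and last of the summer run give 0.0593 /min. Their mean makes the half-life of target against over-reaction 9.88 min, and the asked time holds 2.02 of them.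

Now solve two extremes. If coupling were instantaneous and side product B absent, target would age the whole time and a quarter would survive, which puts the ceiling for over-reaction product at 75.4 %. If target were born evenly over the time, over-reaction product would reach 46.2 %.

To place the flasks, use the pseudo-first-order lifetime of substrate, 1/(k·c(coupling partner)), scaled from the noon substrate decay. It is 1.04 min in south, 2.08 min in east and 4.15 min in south-west. So south belongs near the ceiling. The south-west lifetime, reckoned as charged, is still short beside the asked time, so this lifetime does not by itself put that flask near the lower figure. Even in south-west, target born after one substrate lifetime still sits through more than one half-life, so I expect over-reaction product to lead in the three flasks. Side product B needs substrate and target together, so I expect it to cut deepest in south-west, where substrate lingers longest, and to pull that flask down from the ceiling.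

The forecast names over-reaction product at 68 % in south, over-reaction product at 56 % in east and over-reaction product at 43 % in south-west: “over-reaction product dominates everywhere”.

The flasks give over-reaction product at 67.6 % in south, over-reaction product at 59.6 % in east and over-reaction product at 44.8 % in south-west.

    substrate + coupling partner → target (k = 0.0710 /M/s)
    2 coupling partner → side product A (k = 0.00210 /M/s)
    target → over-reaction product (k = 0.00120 /s)
    substrate + target → side product B (k = 0.0340 /M/s)

South stands 23 percentage points above south-west, and the difference in equivalents of coupling partner is the main reason: south at the lower loading gives 44.8 % instead of 67.6 %. Take a further flask, south with 21.0 equiv of coupling partner at the same time. The count stays 2.02 half-lives of 9.88 min, the ceiling stays 75.4 %, and the substrate lifetime shrinks to 0.257 min. That flask gives 74.0 % over-reaction product and 23.5 % target.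

All runs were computed from invented constants; the scatter is artificial.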